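The strategy reads the ten-membered carbocycle as the rim of a cis-fused decalin: C4 and C9 face each other across the ring (1,6), C9 carries the ketone and C4/C5 the vicinal oxygens, so the bond to cut last is C4–C9. A single Grob fragmentation of a 9-hydroxy-5-mesyloxy decalin unveils the medium ring, the C9 ketone and the Z C4=C5 alkene that later takes the syn-diol. The precursor, built from (R)-carvone in nine steps, has the angular 9-OH and 4-CH3 cis, an equatorial 5-OMs, a 6-OTBS group and a C7 side chain already oxidised at C12, so that no allylic oxidation is needed once the ring alkene exists.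

Key step: step 10

Remark on numbering: locants are those of the ten-membered ring of the target (C1–C10; C11, C12, C13 = lactone α-carbon, carbonyl carbon, methylene; the methyls sit on C4 and C10). In the decalins ring A is C4–C5–C6–C7–C8–C9, ring B is C9–C10–C1–C2–C3–C4, and β is the face of the 9-OH.

Remark on the chemistry: the decalin is taken to be conformationally locked (C10 and the C7 chain cannot both be axial on ring A). A trans-diaxial epoxide opening therefore cannot give the diequatorial 5,6-diol, so O5 is set by oxidation and hydroxyl-directed reduction instead.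

Step 1
Reactants: 1 (R)-carvone; 2 5-bromopent-1-ene
Product: 4 (2S,5S)-2-methyl-2-(pent-4-en-1-yl)-5-(prop-1-en-2-yl)cyclohex-3-en-1-one, via potassium dienolate 3 (not isolated)
Conditions: t-BuOK (1.05 equiv), THF/t-BuOH, 0 °C to rt; then 2, rt
Reagents that add atoms: 5-bromopent-1-ene (compound 2), C=CCCCBr
Why: Reversible deprotonation at the γ-carbon gives the linear dienolate 3, which is alkylated at its α-carbon (deconjugative α-alkylation of an enone), and axial attack on the half-chair with a pseudo-equatorial isopropenyl group should bring the chain in cis to that group (the sense familiar from annulations of dihydrocarvone), which sets C4; any C4 epimer is to be removed by chromatography here or at 5.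

Step 2
Reactants: 4 (2S,5S)-2-methyl-2-(pent-4-en-1-yl)-5-(prop-1-en-2-yl)cyclohex-3-en-1-one
Product: 5 (4S,7S,9R,10S)-4β,10α-dimethyl-7α-(prop-1-en-2-yl)-cis-decal-5-en-9β-ol
Conditions: SmI2 (2.5 equiv), HMPA, t-BuOH, THF, 0 °C to rt
Reagents that add atoms: none
Why: SmI2 ketyl–olefin radical cyclisation (6-exo-trig) forms the C9–C10 bond, and a chair transition state with the bulky samarium-bound oxygen and the alkene terminus both equatorial should give the cis ring fusion (9-O cis to 4-CH3) with the new 10-CH3 trans to the 9-OH.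

Step 3
Reactants: 5 (4S,7S,9R,10S)-4β,10α-dimethyl-7α-(prop-1-en-2-yl)-cis-decal-5-en-9β-ol
Product: 7 (4S,5S,6R,7R,9R,10S)-4β,10α-dimethyl-7α-(prop-1-en-2-yl)-cis-decalin-5β,6β,9β-triol, via osmate ester TMEDA chelate 6 (not isolated)
Conditions: OsO4 (1.05 equiv), TMEDA, CH2Cl2, −78 °C; then aq. Na2SO3, THF, 60 °C
Reagents that add atoms: osmium tetroxide, O=[Os](=O)(=O)=O
Why: In this hydroxyl-directed dihydroxylation the OsO4·TMEDA complex is held by hydrogen bonding to the axial homoallylic 9-OH and should add only to the β face of C5=C6, leaving the undirected isopropenyl alkene alone and setting O6 trans to the C7 side chain; sulfite then frees the triol from chelate 6.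

Step 4
Reactants: 7 (4S,5S,6R,7R,9R,10S)-4β,10α-dimethyl-7α-(prop-1-en-2-yl)-cis-decalin-5β,6β,9β-triol
Product: 8 (4S,5S,6R,7R,9R,10S)-6β-(tert-butyldimethylsilyloxy)-4β,10α-dimethyl-7α-(prop-1-en-2-yl)-cis-decalin-5β,9β-diol
Conditions: TBSCl (1.1 equiv), imidazole, DMF, 0 °C to rt
Reagents that add atoms: tert-butyldimethylsilyl chloride, CC(C)(C)[Si](C)(C)Cl
Why: Selective silyl ether formation should take the equatorial 6-OH, since the 5-OH is axial, neopentyl and hydrogen-bonded to the 9-OH and the 9-OH is tertiary.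

Step 5
Reactants: 8 (4S,5S,6R,7R,9R,10S)-6β-(tert-butyldimethylsilyloxy)-4β,10α-dimethyl-7α-(prop-1-en-2-yl)-cis-decalin-5β,9β-diol
Product: 9 (4R,6R,7R,9R,10S)-6β-(tert-butyldimethylsilyloxy)-9β-hydroxy-4β,10α-dimethyl-7α-(prop-1-en-2-yl)-cis-decalin-5-one
Conditions: Dess–Martin periodinane, NaHCO3, CH2Cl2, 0 °C to rt
Reagents that add atoms: none
Why: Dess–Martin oxidation converts the only secondary alcohol into the C5 ketone under buffered, non-basic conditions that should spare the β-hydroxy ketone from retro-aldol cleavage and the tertiary 9-OH from any reaction.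

Step 6
Reactants: 9 (4R,6R,7R,9R,10S)-6β-(tert-butyldimethylsilyloxy)-9β-hydroxy-4β,10α-dimethyl-7α-(prop-1-en-2-yl)-cis-decalin-5-one
Product: 10 (4S,5R,6R,7R,9R,10S)-6β-(tert-butyldimethylsilyloxy)-4β,10α-dimethyl-7α-(prop-1-en-2-yl)-cis-decalin-5α,9β-diol
Conditions: Me4NBH(OAc)3, MeCN/AcOH, −30 to 0 °C
Reagents that add atoms: none
Why: In this Evans–Saksena reduction the axial 9-OH binds boron and delivers hydride intramolecularly to the β face of the C5 ketone, which should give the 1,3-anti diol with the new 5-OH α and equatorial (5R), trans to O6.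

Step 7
Reactants: 10 (4S,5R,6R,7R,9R,10S)-6β-(tert-butyldimethylsilyloxy)-4β,10α-dimethyl-7α-(prop-1-en-2-yl)-cis-decalin-5α,9β-diol
Product: 11 (4S,5R,6R,7R,9R,10S)-6β-(tert-butyldimethylsilyloxy)-9β-hydroxy-4β,10α-dimethyl-7α-(prop-1-en-2-yl)-cis-decalin-5α-yl methanesulfonate
Conditions: MsCl, Et3N, CH2Cl2, −10 to 0 °C
Reagents that add atoms: methanesulfonyl chloride, CS(=O)(=O)Cl
Why: Mesylation through sulfene reaches the hindered secondary 5-OH while the tertiary 9-OH should stay free at this temperature.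

Step 8
Reactants: 11 (4S,5R,6R,7R,9R,10S)-6β-(tert-butyldimethylsilyloxy)-9β-hydroxy-4β,10α-dimethyl-7α-(prop-1-en-2-yl)-cis-decalin-5α-yl methanesulfonate
Product: 12 (4S,5R,6R,7R,9R,10S)-6β-(tert-butyldimethylsilyloxy)-9β-hydroxy-7α-(3-hydroxyprop-1-en-2-yl)-4β,10α-dimethyl-cis-decalin-5α-yl methanesulfonate
Conditions: SeO2 (cat.), t-BuOOH, CH2Cl2, 0 °C to rt, stopped short of full conversion
Reagents that add atoms: tert-butyl hydroperoxide, CC(C)(C)OO (terminal oxygen source; the oxygen is relayed by the catalyst SeO2, O=[Se]=O)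
Why: Riley-type allylic oxidation (ene reaction, then 2,3-shift) should hydroxylate the methyl group of the isopropenyl unit, which at this stage is the only alkene in the molecule, the tertiary allylic C7–H being shielded by the neighbouring silyl ether.

Step 9
Reactants: 12 (4S,5R,6R,7R,9R,10S)-6β-(tert-butyldimethylsilyloxy)-9β-hydroxy-7α-(3-hydroxyprop-1-en-2-yl)-4β,10α-dimethyl-cis-decalin-5α-yl methanesulfonate
Product: 13 (4S,5R,6R,7R,9R,10S)-6β-(tert-butyldimethylsilyloxy)-7α-[3-(tert-butyldimethylsilyloxy)prop-1-en-2-yl]-9β-hydroxy-4β,10α-dimethyl-cis-decalin-5α-yl methanesulfonate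
Conditions: TBSCl, imidazole, CH2Cl2, 0 °C
Reagents that add atoms: tert-butyldimethylsilyl chloride, CC(C)(C)[Si](C)(C)Cl
Why: Silylation of the primary allylic alcohol is far faster than that of the tertiary 9-OH, so the fragmentation substrate should carry no free hydroxyl other than the one that must ionise.

Step 10
Reactants: 13 (4S,5R,6R,7R,9R,10S)-6β-(tert-butyldimethylsilyloxy)-7α-[3-(tert-butyldimethylsilyloxy)prop-1-en-2-yl]-9β-hydroxy-4β,10α-dimethyl-cis-decalin-5α-yl methanesulfonate
Product: 15 (4Z,6S,7R,10S)-6-(tert-butyldimethylsilyloxy)-7-[3-(tert-butyldimethylsilyloxy)prop-1-en-2-yl]-4,10-dimethylcyclodec-4-en-9-one, via potassium alkoxide 14 (not isolated)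
Conditions: t-BuOK (1.0 equiv), THF, 0 °C; pH 7 phosphate buffer quench
Reagents that add atoms: none
Why: t-BuOK turns the angular 9-OH into alkoxide 14, whose lone pair drives cleavage of the C4–C9 bond while the mesylate leaves from C5, the participating bonds being anti-periplanar in the chair that has 5-OMs, 6-OTBS and the C7 chain equatorial; this is a concerted Grob fragmentation of a 1,3-diol monosulfonate, of the Wharton type long used to open decalin diol monosulfonates to cyclodecenones. The ten-membered ring is not closed by joining two ends: it is already present as the outer atoms C1–C10 of rings A and B and becomes a ring of its own when their shared bond is cut, so no cyclisation mode applies. No stereocentre is formed (C4 and C9 become trigonal; C6, C7 and C10 are spectators), and the alkene geometry follows from the C4/C5 relative configuration: C3, axial on ring A and cis to the mesylate, sits about 60° from C6 about the C4–C5 bond and stays on its side when that bond flattens, which should give the Z alkene. The step needs fragmentation to win over elimination, oxetane formation and epoxide formation, and the substrate provides for this because the equatorial mesylate has no anti-periplanar hydrogen, O6 is capped as a silyl ether and the alkoxide cannot reach the rear of C5 without leaving the chair. One equivalent of base at 0 °C and a buffered quench are chosen so that the new ketone does not epimerise at C10.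

Step 11
Reactants: 15 (4Z,6S,7R,10S)-6-(tert-butyldimethylsilyloxy)-7-[3-(tert-butyldimethylsilyloxy)prop-1-en-2-yl]-4,10-dimethylcyclodec-4-en-9-one
Product: 16 (4Z,6S,7R,10S)-6-hydroxy-7-(3-hydroxyprop-1-en-2-yl)-4,10-dimethylcyclodec-4-en-9-one
Conditions: Bu4NF, AcOH, THF, 0 °C to rt
Reagents that add atoms: none
Why: Acetic-acid-buffered fluoride removes both silyl ethers (desilylation) without a base strong enough to epimerise C10 or an acid strong enough to trigger transannular reactions of the enone.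

Step 12
Reactants: 16 (4Z,6S,7R,10S)-6-hydroxy-7-(3-hydroxyprop-1-en-2-yl)-4,10-dimethylcyclodec-4-en-9-one
Product: 19 (4Z,6S,7R,10S)-4,10-dimethyl-11(13)-methylene-9-oxocyclodec-4-ene-6,12-lactone (trans-fused α-methylene γ-lactone), via hydroxy enal 17 (not isolated), via lactol 18 (not isolated)
Conditions: TEMPO (2,2,6,6-tetramethylpiperidin-1-oxyl, cat.), PhI(OAc)2 (2.5 equiv), CH2Cl2, rt
Reagents that add atoms: none
Why: TEMPO/PhI(OAc)2 oxidises the primary allylic alcohol in preference to the secondary 6-OH to give enal 17, the 6-OH closes the five-membered lactol 18 and a second oxidation gives the lactone (oxidative lactonisation of a 1,4-diol), trans-fused because C6 and C7 are untouched.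

Step 13
Reactants: 19 (4Z,6S,7R,10S)-4,10-dimethyl-11(13)-methylene-9-oxocyclodec-4-ene-6,12-lactone
Product: 20 (4R,5S,6R,7R,10S)-4,5-dihydroxy-4,10-dimethyl-11(13)-methylene-9-oxocyclodecane-6,12-lactone
Conditions: OsO4 (cat.), N-methylmorpholine N-oxide, acetone/H2O, 0 °C
Reagents that add atoms: N-methylmorpholine N-oxide, C[N+]1([O-])CCOCC1; water, O (both oxygens are relayed by the catalyst OsO4, O=[Os](=O)(=O)=O)
Why: In this Upjohn dihydroxylation the electrophilic OsO4 should prefer the electron-rich trisubstituted C4=C5 alkene to the acrylate-type methylene, and with H6 held in the alkene plane by allylic 1,3-strain against C3 the ring carbon C7 covers one face, so syn addition from the open face (the one on which O6 lies) should give the 4R,5S diol, the new hydroxyls being trans to O6 in a flat drawing of the ring.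

Step 14
Reactants: 20 (4R,5S,6R,7R,10S)-4,5-dihydroxy-4,10-dimethyl-11(13)-methylene-9-oxocyclodecane-6,12-lactone; 21 (S)-2-methylbutanoic acid
Product: 23 CNP0144277.6 [(4R,5S,6R,7R,10S)-4-hydroxy-4,10-dimethyl-11(13)-methylene-9-oxo-5-[(2S)-2-methylbutanoyloxy]cyclodecane-6,12-lactone], via O-acylisourea 22 (not isolated)
Conditions: 21 (1.5 equiv), DCC, 4-(dimethylamino)pyridine (cat.), CH2Cl2, 0 °C to rt
Reagents that add atoms: (S)-2-methylbutanoic acid (compound 21), CC[C@H](C)C(=O)O
Why: Steglich esterification through O-acylisourea 22 acylates the secondary 5-OH, the tertiary 4-OH being inert, and acyl transfer at or below room temperature should leave the α-stereocentre of the acid untouched.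

Compound list
1 | (R)-carvone, (5R)-2-methyl-5-(prop-1-en-2-yl)cyclohex-2-en-1-one | CC1=CC[C@H](CC1=O)C(C)=C | starting material
2 | 5-bromopent-1-ene | C=CCCCBr | starting material
3 | potassium (5S)-2-methyl-5-(prop-1-en-2-yl)cyclohexa-1,3-dien-1-olate (linear dienolate of 1) | [K+].[O-]C1=C(C)C=C[C@@H](C(C)=C)C1 | intermediate
4 | (2S,5S)-2-methyl-2-(pent-4-en-1-yl)-5-(prop-1-en-2-yl)cyclohex-3-en-1-one | C=C(C)[C@H]1CC(=O)[C@](CCCC=C)(C)C=C1 | intermediate
5 | (4S,7S,9R,10S)-4β,10α-dimethyl-7α-(prop-1-en-2-yl)-cis-decal-5-en-9β-ol | C=C(C)[C@H]1C[C@@]2(O)[C@@H](C)CCC[C@@]2(C)C=C1 | intermediate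
6 | 5β,6β-osmate ester of 5 with hexavalent osmium, two oxo ligands and chelating TMEDA | C=C(C)[C@H]1C[C@@]2(O)[C@@H](C)CCC[C@@]2(C)[C@@H]3O[Os-2]4(=O)(=O)(O[C@H]13)[N+](C)(C)CC[N+]4(C)C | intermediate
7 | (4S,5S,6R,7R,9R,10S)-4β,10α-dimethyl-7α-(prop-1-en-2-yl)-cis-decalin-5β,6β,9β-triol | C=C(C)[C@H]1C[C@@]2(O)[C@@H](C)CCC[C@@]2(C)[C@H](O)[C@@H]1O | intermediate
8 | (4S,5S,6R,7R,9R,10S)-6β-(tert-butyldimethylsilyloxy)-4β,10α-dimethyl-7α-(prop-1-en-2-yl)-cis-decalin-5β,9β-diol | C=C(C)[C@H]1C[C@@]2(O)[C@@H](C)CCC[C@@]2(C)[C@H](O)[C@@H]1O[Si](C)(C)C(C)(C)C | intermediate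
9 | (4R,6R,7R,9R,10S)-6β-(tert-butyldimethylsilyloxy)-9β-hydroxy-4β,10α-dimethyl-7α-(prop-1-en-2-yl)-cis-decalin-5-one | C=C(C)[C@H]1C[C@@]2(O)[C@@H](C)CCC[C@@]2(C)C(=O)[C@@H]1O[Si](C)(C)C(C)(C)C | intermediate
10 | (4S,5R,6R,7R,9R,10S)-6β-(tert-butyldimethylsilyloxy)-4β,10α-dimethyl-7α-(prop-1-en-2-yl)-cis-decalin-5α,9β-diol | C=C(C)[C@H]1C[C@@]2(O)[C@@H](C)CCC[C@@]2(C)[C@@H](O)[C@@H]1O[Si](C)(C)C(C)(C)C | intermediate
11 | (4S,5R,6R,7R,9R,10S)-6β-(tert-butyldimethylsilyloxy)-9β-hydroxy-4β,10α-dimethyl-7α-(prop-1-en-2-yl)-cis-decalin-5α-yl methanesulfonate | C=C(C)[C@H]1C[C@@]2(O)[C@@H](C)CCC[C@@]2(C)[C@@H](OS(C)(=O)=O)[C@@H]1O[Si](C)(C)C(C)(C)C | intermediate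
12 | (4S,5R,6R,7R,9R,10S)-6β-(tert-butyldimethylsilyloxy)-9β-hydroxy-7α-(3-hydroxyprop-1-en-2-yl)-4β,10α-dimethyl-cis-decalin-5α-yl methanesulfonate | C=C(CO)[C@H]1C[C@@]2(O)[C@@H](C)CCC[C@@]2(C)[C@@H](OS(C)(=O)=O)[C@@H]1O[Si](C)(C)C(C)(C)C | intermediate
13 | (4S,5R,6R,7R,9R,10S)-6β-(tert-butyldimethylsilyloxy)-7α-[3-(tert-butyldimethylsilyloxy)prop-1-en-2-yl]-9β-hydroxy-4β,10α-dimethyl-cis-decalin-5α-yl methanesulfonate (key-step precursor) | C=C(CO[Si](C)(C)C(C)(C)C)[C@H]1C[C@@]2(O)[C@@H](C)CCC[C@@]2(C)[C@@H](OS(C)(=O)=O)[C@@H]1O[Si](C)(C)C(C)(C)C | intermediate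
14 | potassium 9-alkoxide of 13 | C=C(CO[Si](C)(C)C(C)(C)C)[C@H]1C[C@@]2([O-])[C@@H](C)CCC[C@@]2(C)[C@@H](OS(C)(=O)=O)[C@@H]1O[Si](C)(C)C(C)(C)C.[K+] | intermediate
15 | (4Z,6S,7R,10S)-6-(tert-butyldimethylsilyloxy)-7-[3-(tert-butyldimethylsilyloxy)prop-1-en-2-yl]-4,10-dimethylcyclodec-4-en-9-one (key-step product) | C=C(CO[Si](C)(C)C(C)(C)C)[C@H]1CC(=O)[C@@H](C)CCC/C(C)=C\[C@@H]1O[Si](C)(C)C(C)(C)C | intermediate
16 | (4Z,6S,7R,10S)-6-hydroxy-7-(3-hydroxyprop-1-en-2-yl)-4,10-dimethylcyclodec-4-en-9-one | C=C(CO)[C@H]1CC(=O)[C@@H](C)CCC/C(C)=C\[C@@H]1O | intermediate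
17 | 2-[(4Z,6S,7R,10S)-6-hydroxy-4,10-dimethyl-9-oxocyclodec-4-en-7-yl]prop-2-enal | C=C(C=O)[C@H]1CC(=O)[C@@H](C)CCC/C(C)=C\[C@@H]1O | intermediate
18 | 6,12-lactol of 17 (trans-fused 2-hydroxy-3-methylenetetrahydrofuran, both anomers) | C=C1[C@H]2CC(=O)[C@@H](C)CCC/C(C)=C\[C@@H]2OC1O | intermediate
19 | (4Z,6S,7R,10S)-4,10-dimethyl-11(13)-methylene-9-oxocyclodec-4-ene-6,12-lactone | C=C1[C@H]2CC(=O)[C@@H](C)CCC/C(C)=C\[C@@H]2OC1=O | intermediate
20 | (4R,5S,6R,7R,10S)-4,5-dihydroxy-4,10-dimethyl-11(13)-methylene-9-oxocyclodecane-6,12-lactone | C=C1C(=O)O[C@@H]2[C@@H]1CC(=O)[C@@H](C)CCC[C@@](C)(O)[C@H]2O | intermediate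
21 | (S)-2-methylbutanoic acid | CC[C@H](C)C(=O)O | starting material
22 | O-[(S)-2-methylbutanoyl]-N,N'-dicyclohexylisourea | CC[C@H](C)C(=O)OC(=NC1CCCCC1)NC1CCCCC1 | intermediate
23 | CNP0144277.6, (4R,5S,6R,7R,10S)-4-hydroxy-4,10-dimethyl-11(13)-methylene-9-oxo-5-[(2S)-2-methylbutanoyloxy]cyclodecane-6,12-lactone | C=C1C(=O)O[C@@H]2[C@@H]1CC(=O)[C@@H](C)CCC[C@@](C)(O)[C@H]2OC(=O)[C@@H](C)CC | target

Total step count: 14. Longest linear sequence: 14 steps (1 to 23); the acid 21 enters in the last step.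

Steps most likely to fail

Step 1. The nearly flat dienolate may be alkylated with too little facial discrimination at C4, and C-alkylation by an unactivated bromide may be slow enough for α′-alkylation, O-alkylation or loss of HBr from 2 to compete. The fallback sets out from 1 and comes back at 4; it replaces the substrate-controlled alkylation by a catalyst-controlled allylation followed by a two-carbon extension. Dienolate 3 is O-acylated with allyl chloroformate to allyl (5S)-2-methyl-5-(prop-1-en-2-yl)cyclohexa-1,3-dien-1-yl carbonate F1. Pd2(dba)3 with a t-Bu-PHOX ligand (the enantiomer that reinforces the substrate bias) in THF then brings about decarboxylative allylic alkylation (Tsuji reaction) at the α-carbon to give (2S,5S)-2-allyl-2-methyl-5-(prop-1-en-2-yl)cyclohex-3-en-1-one F2. 9-Borabicyclo[3.3.1]nonane should hydroborate only the monosubstituted alkene to the B-alkyl borane F3, which is coupled in the same flask with vinyl bromide (Pd(dppf)Cl2, K3PO4, THF/DMF/H2O; B-alkyl Suzuki–Miyaura coupling) to give 4.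

Step 2. The 6-exo closure onto an unactivated alkene may be slow enough for plain reduction of the ketyl to the secondary alcohol to take over, or control at C9 and C10 may be incomplete. The fallback sets out from 1 and comes back at 5; it forms the C9–C10 bond by a carbanion-type addition instead of a ketyl radical addition. Dienolate 3 is alkylated at the primary carbon of 1,4-dibromopentane to give (2S,5S)-2-(4-bromopentyl)-2-methyl-5-(prop-1-en-2-yl)cyclohex-3-en-1-one F4 (both configurations at the bromine-bearing carbon). SmI2 with HMPA in THF then reduces the secondary bromide, and the alkylsamarium adds to the C9 ketone (intramolecular samarium Barbier reaction, which gives cis-fused bicyclic tertiary alcohols), the methyl group taking the equatorial site of the chair, to give 5.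

Step 13. Facial selectivity of the osmylation on the flexible ten-membered ring may be poor, and some osmylation of the methylene lactone may occur. The fallback sets out from 16 and comes back at 20; it replaces conformational control by delivery from the free 6-OH before the lactone is closed. TBSCl (1.0 equiv) and imidazole silylate only the primary alcohol to give (4Z,6S,7R,10S)-7-[3-(tert-butyldimethylsilyloxy)prop-1-en-2-yl]-6-hydroxy-4,10-dimethylcyclodec-4-en-9-one F5. OsO4·TMEDA in CH2Cl2 at −78 °C, hydrogen-bonded to the allylic 6-OH (allylic delivery should beat the homoallylic path to the side-chain alkene), adds to C4=C5 on the side of that hydroxyl to give the osmate ester TMEDA chelate F6, which aqueous Na2SO3 cleaves to (4R,5S,6R,7R,10S)-7-[3-(tert-butyldimethylsilyloxy)prop-1-en-2-yl]-4,5,6-trihydroxy-4,10-dimethylcyclodecan-9-one F7. Bu4NF/AcOH gives (4R,5S,6R,7R,10S)-4,5,6-trihydroxy-7-(3-hydroxyprop-1-en-2-yl)-4,10-dimethylcyclodecan-9-one F8, and TEMPO/PhI(OAc)2 oxidises its primary allylic alcohol and closes the five-membered lactone onto the 6-OH to give 20.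

Further compounds
F1 | step 1 | allyl (5S)-2-methyl-5-(prop-1-en-2-yl)cyclohexa-1,3-dien-1-yl carbonate | C=CCOC(=O)OC1=C(C)C=C[C@@H](C(C)=C)C1
F2 | step 1 | (2S,5S)-2-allyl-2-methyl-5-(prop-1-en-2-yl)cyclohex-3-en-1-one | C=C(C)[C@H]1CC(=O)[C@](CC=C)(C)C=C1
F3 | step 1 | (2S,5S)-2-[3-(9-borabicyclo[3.3.1]nonan-9-yl)propyl]-2-methyl-5-(prop-1-en-2-yl)cyclohex-3-en-1-one | C=C(C)[C@H]1CC(=O)[C@](CCCB2C3CCCC2CCC3)(C)C=C1
F4 | step 2 | (2S,5S)-2-(4-bromopentyl)-2-methyl-5-(prop-1-en-2-yl)cyclohex-3-en-1-one | C=C(C)[C@H]1CC(=O)[C@](CCCC(C)Br)(C)C=C1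
F5 | step 13 | (4Z,6S,7R,10S)-7-[3-(tert-butyldimethylsilyloxy)prop-1-en-2-yl]-6-hydroxy-4,10-dimethylcyclodec-4-en-9-one | C=C(CO[Si](C)(C)C(C)(C)C)[C@H]1CC(=O)[C@@H](C)CCC/C(C)=C\[C@@H]1O
F6 | step 13 | 4,5-osmate ester of F5 with hexavalent osmium, two oxo ligands and chelating TMEDA | C=C(CO[Si](C)(C)C(C)(C)C)[C@H]1CC(=O)[C@@H](C)CCC[C@@]2(C)O[Os-2]3(=O)(=O)(O[C@H]2[C@@H]1O)[N+](C)(C)CC[N+]3(C)C
F7 | step 13 | (4R,5S,6R,7R,10S)-7-[3-(tert-butyldimethylsilyloxy)prop-1-en-2-yl]-4,5,6-trihydroxy-4,10-dimethylcyclodecan-9-one | C=C(CO[Si](C)(C)C(C)(C)C)[C@H]1CC(=O)[C@@H](C)CCC[C@@](C)(O)[C@@H](O)[C@@H]1O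
F8 | step 13 | (4R,5S,6R,7R,10S)-4,5,6-trihydroxy-7-(3-hydroxyprop-1-en-2-yl)-4,10-dimethylcyclodecan-9-one | C=C(CO)[C@H]1CC(=O)[C@@H](C)CCC[C@@](C)(O)[C@@H](O)[C@@H]1O
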